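**Plan**

- Retrosynthesis: the C2 acetate and the C3 and C7 benzoate C–O bonds are cut first, then the C6–O bond (water opening of a C1–C6 epoxide) and the epoxide C–O bonds (back to a C1=C6 alkene), then C1–C7 (back to a vinyl bromide), and last the C2–O and C3–O bonds, which leads to bromobenzene.
- Enabling feature: the adjacent C2 and C3 carbinol carbons, lying between the C4=C5 alkene and C1, correspond to an ortho,meta C–C bond of a monosubstituted benzene whose substituted carbon is C1; the cyclohexene ring (the only carbocycle) is that benzene ring.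
- Forward: no carbocycle is closed; only a temporary dioxolane and an oxirane are formed. The order is enzymatic cis-dihydroxylation, acetonide, C7 by Stille coupling, hydroxyl-directed epoxidation of C1=C6, C7 benzoate, water opening at C6, C6 silyl ether, acetonide removal, Mitsunobu benzoate at C3, C2 acetate, desilylation.
- Stereochemistry: C2 comes from the enzyme; C1 and C6 from epoxidation anti to the acetonide followed by anti opening at allylic C6; C3 from SN2 inversion of the enzymatically set C3 carbinol.

Key step: step 1

Remark: locants follow the target ring (C1 = quaternary carbon bearing C7, C2 acetate, C3 benzoate, C4=C5, C6 carbinol); β is the ring face carrying the C2 oxygen, α the opposite face. The C1 descriptor alternates between S and R along the route only because CIP priorities change, not the geometry.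
Remark: (tributylstannyl)methanol and the recombinant E. coli strain are assumed to be obtainable from commercial or culture-collection sources.

**Route**

Step 1
Reactants: 1 bromobenzene
Product: 2 (1S,2S)-3-bromocyclohexa-3,5-diene-1,2-diol
Conditions: E. coli JM109(pDTG601) whole cells expressing toluene dioxygenase (IPTG-induced), glucose feed, air, aqueous mineral-salts medium pH 7, 30–35 °C; EtOAc extraction
Reagents that add atoms: dioxygen, O=O
Why: The Rieske-type non-heme iron dioxygenase binds O2 at its mononuclear divalent iron site, receives two electrons from NADH through its reductase, ferredoxin and [2Fe-2S] cluster, and transfers both oxygen atoms to the same face of the C2–C3 (ortho, meta) bond of the bound arene, so that both C–O bonds form in one event and the ring is left as a 1,3-diene. The closest known reaction type is this very one, the enzymatic arene cis-dihydroxylation of monosubstituted benzenes, for which halobenzenes are standard substrates. No ring is closed: the benzene ring itself becomes the carbocycle of the target. The two new stereocentres (target C2 and C3) are both set by the chiral active site, which seats the single substituent in one pocket and thereby exposes one face of one ortho,meta bond, so the (1S,2S) cis-diol is expected. The step needs 2,3- rather than 3,4-regioselectivity and one absolute sense; the lone, medium-sized bromine secures both through that binding mode and remains as the vinyl bromide that later marks C1 for the C1–C7 bond. C2 is thus delivered in the target configuration, while C3 is knowingly formed in the epimeric sense and corrected in step 9.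

Step 2
Reactants: 2 (1S,2S)-3-bromocyclohexa-3,5-diene-1,2-diol
Product: 3 (3aS,7aS)-4-bromo-2,2-dimethyl-3a,7a-dihydro-1,3-benzodioxole
Conditions: 2,2-dimethoxypropane, p-TsOH·H2O (cat.), acetone, 0 °C to rt; Et3N quench
Reagents that add atoms: 2,2-dimethoxypropane, COC(C)(C)OC
Why: Acid-catalysed transacetalisation (acetonide formation) is fast for the cis-diol and locks the dehydration-prone dihydrodiol as a cis-fused dioxolane that can no longer aromatise and that shields the β face for step 4; no stereocentre changes.

Step 3
Reactants: 3 (3aS,7aS)-4-bromo-2,2-dimethyl-3a,7a-dihydro-1,3-benzodioxole; 4 (tributylstannyl)methanol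
Product: 5 [(3aR,7aS)-2,2-dimethyl-3a,7a-dihydro-1,3-benzodioxol-4-yl]methanol
Conditions: Pd(PPh3)4 (5 mol %), CuI (10 mol %), degassed 1,4-dioxane (0.05 M), 70 °C
Reagents that add atoms: (tributylstannyl)methanol 4, CCCC[Sn](CCCC)(CCCC)CO
Why: Migita–Kosugi–Stille coupling, in which zerovalent palladium inserts into the vinyl C1–Br bond, the hydroxymethyl group is transferred from tin (assisted by CuI) and reductive elimination forms C1–C7 under neutral conditions that leave the acetonide and both stereocentres untouched, while dilution and the moderate temperature should hold back Diels–Alder dimerisation of the diene.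

Step 4
Reactants: 5 [(3aR,7aS)-2,2-dimethyl-3a,7a-dihydro-1,3-benzodioxol-4-yl]methanol
Product: 6 [(1S,2S,3S,6S)-1,6-epoxy-2,3-(isopropylidenedioxy)cyclohex-4-en-1-yl]methanol (α-epoxide, β-acetonide)
Conditions: VO(acac)2 (3 mol %), t-BuOOH (1.3 equiv, in decane), CH2Cl2, 0 °C
Reagents that add atoms: tert-butyl hydroperoxide, CC(C)(C)OO
Why: Hydroxyl-directed vanadium-catalysed epoxidation, in which the vanadate ester of the C7 hydroxyl delivers the peroxide oxygen only to the allylic C1=C6 alkene (C4=C5 has no directing group), and because the cis-fused acetonide covers the β face the oxygen should arrive on the α face, setting C1 and C6 together.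

Step 5
Reactants: 6 [(1S,2S,3S,6S)-1,6-epoxy-2,3-(isopropylidenedioxy)cyclohex-4-en-1-yl]methanol
Product: 7 [(1S,2S,3S,6S)-1,6-epoxy-2,3-(isopropylidenedioxy)cyclohex-4-en-1-yl]methyl benzoate
Conditions: BzCl (1.2 equiv), Et3N, DMAP (cat.), CH2Cl2, 0 °C
Reagents that add atoms: benzoyl chloride, O=C(Cl)c1ccccc1
Why: DMAP-catalysed acylation of the primary alcohol under basic, non-nucleophilic conditions installs the C7 benzoate without opening the acid-sensitive vinyl epoxide or touching any stereocentre.

Step 6
Reactants: 7 [(1S,2S,3S,6S)-1,6-epoxy-2,3-(isopropylidenedioxy)cyclohex-4-en-1-yl]methyl benzoate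
Product: 8 [(1S,2S,3S,6R)-1,6-dihydroxy-2,3-(isopropylidenedioxy)cyclohex-4-en-1-yl]methyl benzoate
Conditions: HClO4 (5 mol %, aq.), THF/H2O (3:1), 0 °C; NaHCO3 quench
Reagents that add atoms: water, O
Why: Acid-catalysed anti hydrolysis of a vinyl epoxide (Fürst–Plattner-type opening with SN2 character), in which the allylic C6–O bond is the activated one whereas C1 is fully substituted and flanked by two oxygen-bearing carbons, so water should enter at C6 from the β face with inversion, giving the β C6 carbinol and leaving the α tertiary C1 hydroxyl, while the brief cold contact with dilute acid should spare the acetonide and the ester.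

Step 7
Reactants: 8 [(1S,2S,3S,6R)-1,6-dihydroxy-2,3-(isopropylidenedioxy)cyclohex-4-en-1-yl]methyl benzoate
Product: 9 [(1R,2S,3S,6R)-6-(tert-butyldimethylsilyloxy)-1-hydroxy-2,3-(isopropylidenedioxy)cyclohex-4-en-1-yl]methyl benzoate
Conditions: TBSOTf (1.1 equiv), 2,6-lutidine, CH2Cl2, −78 °C
Reagents that add atoms: tert-butyldimethylsilyl trifluoromethanesulfonate, CC(C)(C)[Si](C)(C)OS(=O)(=O)C(F)(F)F
Why: Silylation with a silyl triflate at low temperature distinguishes the secondary allylic C6 hydroxyl from the tertiary C1 hydroxyl, masking the second allylic carbinol so that only C3 can be activated in step 9 and the trans-1,6-diol cannot close back to an epoxide there.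

Step 8
Reactants: 9 [(1R,2S,3S,6R)-6-(tert-butyldimethylsilyloxy)-1-hydroxy-2,3-(isopropylidenedioxy)cyclohex-4-en-1-yl]methyl benzoate
Product: 10 [(1R,2S,3S,6R)-6-(tert-butyldimethylsilyloxy)-1,2,3-trihydroxycyclohex-4-en-1-yl]methyl benzoate
Conditions: TFA/H2O (9:1), CH2Cl2, 0 °C, short contact; toluene co-evaporation
Reagents that add atoms: none
Why: Acid-catalysed acetal hydrolysis releases the cis C2/C3 diol, while the hindered secondary TBS ether next to the quaternary C1 and the benzoate should withstand short contact with cold aqueous TFA; no stereocentre is involved.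

Step 9
Reactants: 10 [(1R,2S,3S,6R)-6-(tert-butyldimethylsilyloxy)-1,2,3-trihydroxycyclohex-4-en-1-yl]methyl benzoate; 11 benzoic acid
Product: 12 [(1R,2S,3R,6R)-3-(benzoyloxy)-6-(tert-butyldimethylsilyloxy)-1,2-dihydroxycyclohex-4-en-1-yl]methyl benzoate
Conditions: PPh3 (1.5 equiv), DIAD (1.5 equiv), THF, 0 °C to rt
Reagents that add atoms: benzoic acid 11, OC(=O)c1ccccc1
Why: Mitsunobu reaction, in which of the three free hydroxyls only C3 is both allylic and unhindered (C2 is neopentyl-like next to C1, C1 is tertiary), so its phosphonium-activated oxygen should be displaced by benzoate from the α face in an SN2 step that inverts C3 to the target configuration, the cis C2 hydroxyl being unable to displace it as an epoxide.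

Step 10
Reactants: 12 [(1R,2S,3R,6R)-3-(benzoyloxy)-6-(tert-butyldimethylsilyloxy)-1,2-dihydroxycyclohex-4-en-1-yl]methyl benzoate
Product: 13 [(1R,2S,3R,6R)-2-(acetyloxy)-3-(benzoyloxy)-6-(tert-butyldimethylsilyloxy)-1-hydroxycyclohex-4-en-1-yl]methyl benzoate
Conditions: Ac2O (1.5 equiv), pyridine, DMAP (cat.), CH2Cl2, 0 °C
Reagents that add atoms: acetic anhydride, CC(=O)OC(C)=O
Why: DMAP-catalysed acetylation acylates the remaining secondary C2 hydroxyl while the tertiary C1 hydroxyl is inert under these mild conditions, and the cold, short reaction should prevent migration of the C3 benzoate.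

Step 11
Reactants: 13 [(1R,2S,3R,6R)-2-(acetyloxy)-3-(benzoyloxy)-6-(tert-butyldimethylsilyloxy)-1-hydroxycyclohex-4-en-1-yl]methyl benzoate
Product: 14 [(1S,2S,3R,6R)-2-(acetyloxy)-3-(benzoyloxy)-1,6-dihydroxycyclohex-4-en-1-yl]methyl benzoate (CNP0160999.2)
Conditions: HF·pyridine, pyridine/THF, 0 °C to rt
Reagents that add atoms: none
Why: Fluoride-induced cleavage of the Si–O bond with buffered HF·pyridine, mildly acidic throughout, frees the C6 hydroxyl without the base-catalysed acyl migrations that could move the C2 acetate or the C7 benzoate onto neighbouring hydroxyls.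

**Compound list**

1 | bromobenzene | Brc1ccccc1 | starting material
2 | (1S,2S)-3-bromocyclohexa-3,5-diene-1,2-diol | O[C@H]1[C@@H](O)C=CC=C1Br | intermediate
3 | (3aS,7aS)-4-bromo-2,2-dimethyl-3a,7a-dihydro-1,3-benzodioxole | CC1(C)O[C@H]2[C@@H](O1)C=CC=C2Br | intermediate
4 | (tributylstannyl)methanol | CCCC[Sn](CCCC)(CCCC)CO | starting material
5 | [(3aR,7aS)-2,2-dimethyl-3a,7a-dihydro-1,3-benzodioxol-4-yl]methanol | CC1(C)O[C@H]2[C@@H](O1)C=CC=C2CO | intermediate
6 | [(1S,2S,3S,6S)-1,6-epoxy-2,3-(isopropylidenedioxy)cyclohex-4-en-1-yl]methanol (α-epoxide, β-acetonide) | CC1(C)O[C@H]2[C@@H](O1)C=C[C@@H]3O[C@]23CO | intermediate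
7 | [(1S,2S,3S,6S)-1,6-epoxy-2,3-(isopropylidenedioxy)cyclohex-4-en-1-yl]methyl benzoate | CC1(C)O[C@H]2[C@@H](O1)C=C[C@@H]3O[C@]23COC(=O)c1ccccc1 | intermediate
8 | [(1S,2S,3S,6R)-1,6-dihydroxy-2,3-(isopropylidenedioxy)cyclohex-4-en-1-yl]methyl benzoate | CC1(C)O[C@H]2[C@@H](O1)C=C[C@@H](O)[C@@]2(O)COC(=O)c1ccccc1 | intermediate
9 | [(1R,2S,3S,6R)-6-(tert-butyldimethylsilyloxy)-1-hydroxy-2,3-(isopropylidenedioxy)cyclohex-4-en-1-yl]methyl benzoate | CC1(C)O[C@H]2[C@@H](O1)C=C[C@@H](O[Si](C)(C)C(C)(C)C)[C@@]2(O)COC(=O)c1ccccc1 | intermediate
10 | [(1R,2S,3S,6R)-6-(tert-butyldimethylsilyloxy)-1,2,3-trihydroxycyclohex-4-en-1-yl]methyl benzoate | O[C@H]1[C@@H](O)C=C[C@@H](O[Si](C)(C)C(C)(C)C)[C@@]1(O)COC(=O)c1ccccc1 | intermediate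
11 | benzoic acid | OC(=O)c1ccccc1 | starting material
12 | [(1R,2S,3R,6R)-3-(benzoyloxy)-6-(tert-butyldimethylsilyloxy)-1,2-dihydroxycyclohex-4-en-1-yl]methyl benzoate | O[C@H]1[C@H](OC(=O)c2ccccc2)C=C[C@@H](O[Si](C)(C)C(C)(C)C)[C@@]1(O)COC(=O)c1ccccc1 | intermediate
13 | [(1R,2S,3R,6R)-2-(acetyloxy)-3-(benzoyloxy)-6-(tert-butyldimethylsilyloxy)-1-hydroxycyclohex-4-en-1-yl]methyl benzoate | CC(=O)O[C@H]1[C@H](OC(=O)c2ccccc2)C=C[C@@H](O[Si](C)(C)C(C)(C)C)[C@@]1(O)COC(=O)c1ccccc1 | intermediate
14 | [(1S,2S,3R,6R)-2-(acetyloxy)-3-(benzoyloxy)-1,6-dihydroxycyclohex-4-en-1-yl]methyl benzoate (CNP0160999.2) | CC(=O)O[C@H]1[C@H](OC(=O)c2ccccc2)C=C[C@@H](O)[C@@]1(O)COC(=O)c1ccccc1 | target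

**Step count**

Total: 11 steps. Longest linear sequence: 11 steps, from bromobenzene 1 to target 14; stannane 4 and benzoic acid 11 are purchased.

**Steps most likely to fail**

1. Step 9 (Mitsunobu inversion at C3). The activation may spread over the cis C2/C3 diol as a cyclic phosphorane that collapses without C3 selectivity, benzoate may attack C5 in an SN2′ sense with allylic transposition, or the C1 alkoxide may close onto an activated C2. Fallback: setting out from triol 10, SOCl2 and Et3N in CH2Cl2 at 0 °C should tie the cis C2/C3 diol into the cyclic 2,3-sulfite of 10 (configuration at carbon as in 10, epimers at sulfur, C1 hydroxyl free) F1. PhCO2Cs in DMF at 60–70 °C should then attack the allylic C3 carbon in an SN2 step with inversion, giving the C2 hydrogen sulfite half-ester of 12 (C3 benzoate α) F2. F2 is not isolated but hydrolysed with dilute aqueous H2SO4 in THF during work-up, returning to the route at benzoate 12.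

2. Step 6 (water opening of the vinyl epoxide). The protonated epoxide may ionise to an allyl cation, with loss of anti stereospecificity and 1,4-addition of water at C4; the C7 benzoate carbonyl may participate at C1; or the acetonide may hydrolyse at the same time. Fallback: setting out from epoxy alcohol 6, before any ester is present, the epoxide is opened by water alone in H2O/1,4-dioxane at 60 °C (water-promoted, no added acid). Hydrogen-bond activation should favour SN2 attack at allylic C6 and no ester can participate, giving (1S,2S,3S,6R)-1-(hydroxymethyl)-2,3-(isopropylidenedioxy)cyclohex-4-ene-1,6-diol F3. The primary C7 hydroxyl of F3 is then benzoylated selectively (BzCl, 2,4,6-collidine, CH2Cl2, −40 °C), returning to the route at diol 8.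

3. Step 3 (Stille hydroxymethylation). The bromodiene may dimerise by Diels–Alder reaction at the coupling temperature while transfer of the hydroxymethyl group from tin is slow, and the stannane may be lost by protodestannylation. Fallback: setting out from bromide 3, palladium-catalysed methoxycarbonylation (Pd(OAc)2, PPh3, CO 1 atm, MeOH, Et3N, DMF, 50 °C) forms the C1–C7 bond by CO insertion, which needs no transmetalation, and should give methyl (3aR,7aS)-2,2-dimethyl-3a,7a-dihydro-1,3-benzodioxole-4-carboxylate F4. Reduction with i-Bu2AlH (CH2Cl2, −78 °C) returns to the route at dienol 5.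

**Further compounds**

F1 | step 9 | cyclic 2,3-sulfite of triol 10, [(1S,2S,3S,6R)-6-(tert-butyldimethylsilyloxy)-1-hydroxy-2,3-(sulfinyldioxy)cyclohex-4-en-1-yl]methyl benzoate | O=S1O[C@H]2[C@@H](O1)C=C[C@@H](O[Si](C)(C)C(C)(C)C)[C@@]2(O)COC(=O)c1ccccc1
F2 | step 9 | C2 hydrogen sulfite half-ester of 12, [(1S,2S,3R,6R)-3-(benzoyloxy)-6-(tert-butyldimethylsilyloxy)-1-hydroxy-2-(sulfinooxy)cyclohex-4-en-1-yl]methyl benzoate | OS(=O)O[C@H]1[C@H](OC(=O)c2ccccc2)C=C[C@@H](O[Si](C)(C)C(C)(C)C)[C@@]1(O)COC(=O)c1ccccc1
F3 | step 6 | (1S,2S,3S,6R)-1-(hydroxymethyl)-2,3-(isopropylidenedioxy)cyclohex-4-ene-1,6-diol | CC1(C)O[C@H]2[C@@H](O1)C=C[C@@H](O)[C@@]2(O)CO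
F4 | step 3 | methyl (3aR,7aS)-2,2-dimethyl-3a,7a-dihydro-1,3-benzodioxole-4-carboxylate | CC1(C)O[C@H]2[C@@H](O1)C=CC=C2C(=O)OC
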